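The numbers of this flask belong to no real substance, and the outcome is calculated.

I started with the easy step of setting out the flasks and what was asked.

the same everywhere: D 1.10 equiv; time 40 min

| run | J |
|---|---|
| south | 0.0040 M |
| north-east | 0.012 M |
| south-west | 0.030 M |
| west | 0.10 M |

    J + D → J.D (k1 = 1.85 L mol⁻¹ min⁻¹)
    J + D → G (k2 = 1.58 L mol⁻¹ min⁻¹)
    J + D → Z (k3 = 2.64 L mol⁻¹ min⁻¹)
    L ⇌ J.D, rate k4*(cs4 - [J.D]) while solid is left; crystals form when [J.D] > cs4 (cs4 = 7.2 mM, k4 = 0.151 min⁻¹)
    2 J → J2 (k5 = 0.0427 L mol⁻¹ min⁻¹)

- a species is counted by the J in it: one J2 counts as two
- amounts and yields of J.D count L too
- where a step has two of a species, its rate is k times that concentration squared, and two are used at each turn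
- given per volume of solution although it is solid: L
- "hardly changes" means that all values lie within two and a half points (for a concentration: within two and a half percent of the largest)
- run time (south): 40 min

* share of J.D in all that became J.D or G or Z for south, north-east, south-west, west, in this order
* how the row runs (falls, then rises / falls all the way / hardly changes / rises all the way / rises, then falls)

J.D, G and Z form at 1.85 L mol⁻¹ min⁻¹, 1.58 L mol⁻¹ min⁻¹ and 2.64 L mol⁻¹ min⁻¹ times c(J) c(D), so dividing any one of these rates by another cancelled c(J) c(D), however both concentrations moved. Integrating from zero then gave amounts formed in the ratio of the constants, with no time left in the expression. I named the first constant over the sum of the three the branch share 30.5 %, which is the selectivity for J.D among these parallel steps.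

Then I read the table of flasks from top to bottom. Going from south to west, c(J) rose 25.0-fold at a steady 1.10 equiv of D, so the starting product c(J) c(D) rose 625-fold, yet that is the product that had cancelled. Setting the small loss to J2 aside and taking the charged J through the three steps, I reckoned 1.22 mM of J.D for the south row and 3.66 mM for the north-east row, both below the solubility 7.2 mM. The same reckoning gave 9.14 mM for the south-west row and 30.5 mM for the west row, both above it, so I expected crystals in those two. L is counted with J.D, however, so crystals move J.D without changing the count. The dimerisation of J lowers the common factor c(J) and leaves the ratio alone. I therefore committed to 30.5 % for south, north-east, south-west and west alike.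

The forecast gave 30.48 %, 30.48 %, 30.48 % and 30.48 %, a row that hardly changes, on the ground of “the same rate order”.

The simulation gave 30.5 %, 30.5 %, 30.5 % and 30.5 %, a row that hardly changes.

In south, the step to Z used J at 1.4 times the rate of the step to J.D at the start, 1.4 times at 13.2 min and 1.4 times at 40.0 min, while the half-life of J by the step to G lengthened from 100 min to 190 min. In west at 40.0 min, the branch share applied to G at 25.6 % and Z at 42.7 % called for 30.0 % of J.D, and the flask held 29.9 %, with L at 22.5 % counted within it.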